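Moles per litre, not percent of charge, are the unit in which the earlier runs can be compared.

| flask | substrate | partner | remark | time |
|---|---|---|---|---|
| epsilon | 0.17 M | 0.20 M | run made earlier |  |
| delta | 0.50 M | 0.20 M | run made earlier |  |
| north-east | 0.25 M | 0.200 M |  | 25 h |
| north | 0.25 M | 0.625 M |  | 25 h |
| east | 0.25 M | 1.00 M |  | 25 h |

| run | time / h | bis adduct / % | triple product / % |
|---|---|---|---|
| epsilon | 1.33 | 29 | 0 |
| epsilon | 2.00 | 32 | 2 |
| epsilon | 3.00 | 31 | 1 |
| epsilon | 4.00 | 31 | 2 |
| epsilon | 6.00 | 33 | 0 |
| epsilon | 10.0 | 33 | 1 |
| epsilon | 15.0 | 33 | 2 |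
| delta | 0.833 | 10 | 0 |
| delta | 2.50 | 10 | 0 |
| delta | 4.00 | 11 | 0 |
| delta | 6.00 | 8 | 0 |
| delta | 10.0 | 12 | 2 |
| delta | 12.0 | 10 | 0 |
| delta | 15.0 | 11 | 1 |

(scatter of a reading: 1.5 percentage points)



* how much bis adduct is there at the end, in percent of the substrate charged: for each flask in turn (north-east, north, east)

I take the bis adduct plateau as the mean of the last 3 readings of each run, multiplied by the substrate charged:

D(epsilon) = 0.0561 M
D(delta) = 0.0550 M

The two plateaus are about the same, although substrate goes from 0.17 M to 0.50 M at equal partner. In powers of ten, the slope of plateau against substrate charge is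

n = lg(D(delta)/D(epsilon)) / lg(charge ratio) = −0.0184

So I read partner as the limiting reagent and carry Y = 0.278, the partner yield: plateau bis adduct per partner charged.

Now I draw my own curve of end yield against partner charge c(B), at substrate charge c(A) = 0.25 M:

yield = Y c(B)/c(A), with initial slope 1.11 L mol⁻¹

On logarithmic axes this is a line of slope one. It passes 22.2% at 0.200 M and 69.4% at 0.625 M. Its knee lies where it meets the substrate charged:

c* = c(A)/Y = 0.900 M

Above the knee my curve runs level at 100%. East, at 1.00 M, lies past the knee, so I commit to a figure below that level but name none: triple product reads 2% at the end of epsilon, and I read no rate for the onward step from that.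

The forecast gives 22%, 62% and 75%, and says “shade the last two values down, the east flask most”. At north it stands lower than my line.

The flasks end at 22.8%, 69.4% and 45.2%.

    substrate + partner → mono adduct + by-product (k = 0.120 L mol⁻¹ min⁻¹)
    partner + mono adduct → bis adduct + by-product (k = 0.370 L mol⁻¹ min⁻¹)
    partner + bis adduct → triple product + by-product (k = 0.0120 L mol⁻¹ min⁻¹)
    partner → decomposed reagent (k = 0.00510 min⁻¹)
    mono adduct → side product (k = 0.00780 min⁻¹)
    crystals ⇌ by-product, rate k6*(cs6 - [by-product]) while solid is left; crystals form when [by-product] > cs6 (solubility = 0.200 M, k = 3.60 min⁻¹)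

The forecast for east stands 30 percentage points above the flask. Read back, Y is 0.285 in north-east and 0.278 in north, but 0.113 in east, past the knee. In north-east, half the turnover to bis adduct is done by 0.371 h, and partner stands at 0% at the end with 54% of the substrate left. In east, substrate is down to 0.0138% of its charge after 12.5 h, and the step from partner + bis adduct has run as well, so that the flask ends at 51.4% triple product beside 45.2% bis adduct.

(Readings and results stem from a simulated flask for substances that don't exist; the scatter is artificial.)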